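## Analysis of the target

The target consists of two coumarins (2H-chromen-2-ones) joined by one diaryl ether oxygen. With coumarin numbering in each half, unit A is a 7-hydroxycoumarin carrying the bridging oxygen on C6, and unit B is a 6,7-dihydroxycoumarin carrying it on C5. "Ring A" and "ring B" below mean the benzene rings of the two units, and "pyranone A" and "pyranone B" their lactone rings. There is no stereocentre and no element of chirality to control. The sensitive groups are the two lactones, which hydroxide opens, and the three phenols; the 6,7-pair of unit B is a catechol that oxidises easily, so the phenols should be uncovered last under acidic, non-oxidising conditions. The difficulty is the ether: its unit B carbon, C5, lies between C4a (peri to C4–H) and the oxygenated C6 in a ring bearing four oxygens. An aryl–oxygen coupling there is hindered, and the oxygens of both rings must be told apart. The plan rests on ring A, where C8a–O is para to the aryloxy carbon C6 and meta to C7–O, with C5 and C8 unsubstituted. This is the pattern produced when a vinylketene supplying C8a, C6, C5 and C4a is annulated with an alkoxyacetylene supplying C8 and C7, so ring A can be grown on the oxygen already attached to C5 of unit B.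

## Retrosynthetic reasoning

**20 to 19.** The last bonds cut are the three O–alkyl bonds: two O–CH3 on unit B and the O–C2H5 on C7 of unit A. All three fall under one Lewis-acid dealkylation, so no differentiation is needed at the end, and the catechol appears only in the final acidic step. The forward reaction must leave the diaryl ether and both lactones intact.

**19 to 16 and 17.** Pyranone A is disconnected at C4–C4a and O1–C2, giving phenol 16 and the three-carbon unit 17. This works because 16 has exactly one free hydroxyl, on C8a, and its C7 oxygen is capped. The forward annulation must attack the ring carbon ortho to the hydroxyl and para to the ethoxy group (the future C4a), not the crowded position between the two oxygens.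

**16 to 10 and 11 (key disconnection).** Ring A is cut at C8–C8a, C6–C7 and C4a–C8a. This leads back to acid chloride 10 as the precursor of aryloxy(vinyl)ketene 12, and to ynol ether 11. Cutting the aryl–oxygen bond instead would require a coupling at the hindered C5 of unit B or by a hindered phenoxide; here that oxygen is already in place and ring A is assembled around it. The forward cascade must pass through cyclobutenone 13, dienylketene 14 and dienone 15, with the ethoxy group ending next to the aryloxy carbon.

**10 to 6 and 7.** The acid chloride comes from acid 9 and that from ester 8. The O–C(sp3) bond of 8 is cut to give phenol 6 and hydroxy ester 7, joined by Mitsunobu etherification. A substitution at an activated secondary carbinol tolerates a hindered oxygen nucleophile far better than an aryl coupling would. The new centre need not be controlled because it becomes sp2 in 12.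

**6 to 1.** The C5–O bond of 6 is traced to the formyl group of 4 (Baeyer–Villiger oxidation, through formate 5). The C5–CHO bond is traced to ortho-formylation of phenol 1, with a methylation (3 to 4) in between. In 1 the lactone already exists and C5 is the only free position ortho to the hydroxyl, so the regiochemistry is fixed by the substrate. Annulating a pyranone onto a trioxygenated phenol with one differentiated oxygen would instead have to choose between two non-equivalent ortho positions.

## Alternatives that were turned down

**Alternative 1:** Both O1–C8a bonds are disconnected, leading to the (E,E)-bis-cinnamic acid A2.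
- **Forward key step:** a flavin-type photocatalyst in air would isomerise both alkenes to Z and oxidise each arene, so that each carboxylate oxygen closes onto C8a of its own ring, giving the trimethyl ether A1.
- **For it:** both pyranones form in one operation, protection is uniformly methyl, and no ketene or ynol ether is handled. Once the ether is in hand it is at least as short as the chosen route.
- **Against it:** the hindered diaryl ether of A2 must first be made by coupling at the future C5 of unit B, which is the hard bond. In the ring A half the acid has two free ortho positions (future C8a and C5) with only a para-oxygen bias between them. Ring A, with two oxygens, is much harder to oxidise than ring B, with three, so one set of conditions must serve two different arenes.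
- **Comparison:** the chosen route fixes every ring A position through connectivity and never forms the aryl–oxygen bond by coupling.

**Alternative 2:** Ring B is disconnected at C5–C6 and C4a–C8a into the bis-silyloxy diene A4 and the aryloxy ynal A5.
- **Forward key step:** Diels–Alder addition and aromatisation by loss of the acetal methoxy group would give salicylaldehyde A3 with all substituents of ring B in place.
- **For it:** it builds the more crowded ring, where a benzannulation pays most, and is in that respect more ambitious than the chosen route. Cycloadditions of siloxydienes with ynones are established.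
- **Against it:** A5 is a push–pull alkyne whose reacting carbon bears a donor oxygen, so it is a sluggish dienophile and prone to hydration. A3 carries ring A as a 2,4-dimethoxyphenyl group, with the C8a and C7 oxygens of unit A both as methyl ethers. Pyranone A needs a free C8a hydroxyl, so a selective demethylation between two similar anisole oxygens is required, in addition to closing pyranone B.
- **Comparison:** the chosen benzannulation delivers 16 with this differentiation built in (C8a–OH free, C7–O as ethyl ether), two steps from the target.

**Alternative 3:** The C7–O bond of unit A and the C6–O bond of unit B are traced to formyl groups in dialdehyde A7, whose ether is available by formyl-activated nucleophilic aromatic substitution.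
- **Forward key step:** a peracid converts both aldehydes into aryl formates by aryl migration to oxygen, and solvolysis gives bis-phenol A6.
- **For it:** every reaction is textbook chemistry, and the formyl groups both activate the ether formation and mark the later hydroxyls. On reliability it is stronger than the chosen route.
- **Against it:** in A6 the oxygens of unit A are the wrong way round for the endgame: C7–OH is free and C8a–O is a methyl ether. Two phenols must be protected, one of two aryl methyl ethers cleaved selectively, pyranone A annulated, and everything unmasked.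
- **Comparison:** the chosen route accepts one unprecedented step and reaches the target two steps after it with no selective deprotection.

Key step: step 7

**Assumptions.** The side-chain carbon C2 of 7 to 10 is carried as the racemate, because it becomes sp2 in ketene 12; no stereodescriptor is written for these compounds. Compounds 1, 7, 11 and 17 are taken as purchasable.

## Route

Step 1
Reactants: 1 6-hydroxy-7-methoxy-2H-chromen-2-one (isoscopoletin)
Product: 3 6-hydroxy-7-methoxy-2-oxo-2H-chromene-5-carbaldehyde, via hydroxymethyl phenol 2 (not isolated)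
Conditions: MgCl2, Et3N, (CH2O)n, MeCN, reflux; then 1 M HCl
Reagents that add atoms: paraformaldehyde (formaldehyde), C=O
Why: Magnesium-mediated ortho-formylation of a phenol (Casnati–Skattebøl reaction): the phenoxide formed with MgCl2/Et3N delivers magnesium-bound formaldehyde only ortho to its oxygen, and C5 is the single free ortho position because C7 bears OMe. The benzylic alkoxide 2 is oxidised to the aldehyde by hydride transfer to a second formaldehyde; the lactone is inert to the amine base.

Step 2
Reactants: 3 6-hydroxy-7-methoxy-2-oxo-2H-chromene-5-carbaldehyde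
Product: 4 6,7-dimethoxy-2-oxo-2H-chromene-5-carbaldehyde
Conditions: MeI, K2CO3, DMF, 40 °C
Reagents that add atoms: iodomethane, CI
Why: Williamson methylation of the hydrogen-bonded salicylaldehyde hydroxyl. It precedes the oxidation so that C6–O is capped and C5–O will be the only free hydroxyl of 6.

Step 3
Reactants: 4 6,7-dimethoxy-2-oxo-2H-chromene-5-carbaldehyde
Product: 6 5-hydroxy-6,7-dimethoxy-2H-chromen-2-one, via aryl formate 5 (not isolated)
Conditions: mCPBA, CH2Cl2, 25 °C; then MeOH, Et3N (cat.), 25 °C
Reagents that add atoms: 3-chloroperoxybenzoic acid (mCPBA), O=C(OO)c1cccc(Cl)c1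
Why: Baeyer–Villiger (Dakin-type) oxidation: in the Criegee adduct the aryl group, made electron-rich by the ortho methoxy group, migrates in preference to hydrogen, and mild methanolysis of formate 5 frees the phenol. The electron-poor C3=C4 alkene of the coumarin is not epoxidised by the peracid.

Step 4
Reactants: 6 5-hydroxy-6,7-dimethoxy-2H-chromen-2-one; 7 methyl 2-hydroxybut-3-enoate (racemic)
Product: 8 methyl 2-[(6,7-dimethoxy-2-oxo-2H-chromen-5-yl)oxy]but-3-enoate (racemic)
Conditions: PPh3, DIAD, THF, 0 → 25 °C
Reagents that add atoms: none
Why: Mitsunobu etherification: phenol 6, whose acidity is raised by conjugation with the lactone carbonyl, is displaced onto the oxyphosphonium of 7 by SN2 at a carbinol carbon activated by both the ester and the vinyl group. The hindrance lies on the nucleophilic oxygen, which this substitution tolerates; the new centre is racemic and is erased in step 7.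

Step 5
Reactants: 8 methyl 2-[(6,7-dimethoxy-2-oxo-2H-chromen-5-yl)oxy]but-3-enoate
Product: 9 2-[(6,7-dimethoxy-2-oxo-2H-chromen-5-yl)oxy]but-3-enoic acid (racemic)
Conditions: LiOH·H2O, THF/H2O, 0 °C; then 1 M HCl to pH 2
Reagents that add atoms: LiOH (lithium hydroxide), [Li+].[OH-]
Why: Saponification of an alpha-aryloxy ester is fast at 0 °C and the resulting carboxylate resists further deprotonation at C2. Any lactone opened by hydroxide recloses on acidification because the C3=C4 alkene stays cis.

Step 6
Reactants: 9 2-[(6,7-dimethoxy-2-oxo-2H-chromen-5-yl)oxy]but-3-enoic acid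
Product: 10 2-[(6,7-dimethoxy-2-oxo-2H-chromen-5-yl)oxy]but-3-enoyl chloride (racemic)
Conditions: (COCl)2, DMF (cat.), CH2Cl2, 0 → 25 °C; evaporate
Reagents that add atoms: oxalyl chloride, O=C(Cl)C(Cl)=O
Why: Acid chloride formation through the chloroiminium species from DMF, under neutral conditions at low temperature. The by-products are gases, so crude 10 is used directly.

Step 7
Reactants: 10 2-[(6,7-dimethoxy-2-oxo-2H-chromen-5-yl)oxy]but-3-enoyl chloride; 11 ethoxyacetylene
Product: 16 5-(2-ethoxy-4-hydroxyphenoxy)-6,7-dimethoxy-2H-chromen-2-one, via ketene 12 (not isolated), via cyclobutenone 13 (not isolated), via dienylketene 14 (not isolated), via cyclohexadienone 15 (not isolated)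
Conditions: Et3N, 11 (excess), toluene, 0 → 25 °C, slow addition of 10; filter, evaporate excess 11; toluene, 100 °C (sealed tube)
Reagents that add atoms: none
Why: Proposed new method: Et3N dehydrochlorinates 10, whose C2–H is acidified by the carbonyl, the aryloxy oxygen and the vinyl group, to the aryloxy(vinyl)ketene 12; the unsubstituted, nucleophilic carbon of ynol ether 11 attacks the ketene carbonyl carbon and the ethoxy-bearing carbon bonds to the ketene alpha-carbon, so the [2+2] cycloaddition across the ketene C=C bond gives cyclobutenone 13 (C8–C8a and C6–C7) with OEt next to the aryloxy carbon. At 100 °C 13 opens by conrotatory 4π electrocyclic cleavage of its C(=O)–C(OAr) bond, the donor aryloxy group turning outward and the vinyl group inward, which gives the (3Z)-dienylketene 14. Ring A, the only ring left by the step, then closes by thermal disrotatory 6π electrocyclisation (C4a–C8a), and cyclohexadienone 15 tautomerises to phenol 16. No stereocentre is created that survives: the centres of 10 and 13 both end as sp2 carbons. The closest known reaction types are the Danheiser benzannulation of vinylketenes with alkoxy- and siloxyalkynes and the thermal rearrangement of 4-alkoxy-4-vinylcyclobutenones to hydroquinone monoethers (Moore rearrangement); new here is that an alpha-aryloxy vinylketene is made by dehydrochlorination and caught by the ynol ether. The step needs regioselectivity in the [2+2] event, which the matched polarity of ketene and ynol ether secures, periselectivity for the ketene C=C bond over the diene, which is the normal behaviour of vinylketenes, and an unacylated product, which is secured by completing ketene formation at 25 °C and removing excess 11 before heating. A Claisen shift of the aryl allyl ether units is excluded because both positions ortho to the ether oxygen on ring B (C4a and C6) are substituted.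

Step 8
Reactants: 16 5-(2-ethoxy-4-hydroxyphenoxy)-6,7-dimethoxy-2H-chromen-2-one; 17 ethyl propiolate
Product: 19 6-[(6,7-dimethoxy-2-oxo-2H-chromen-5-yl)oxy]-7-ethoxy-2H-chromen-2-one, via cinnamate ester 18 (not isolated)
Conditions: ZnCl2, dioxane, 100 °C
Reagents that add atoms: none
Why: Pechmann-type annulation with a propiolate: ZnCl2 activates 17 for Friedel–Crafts conjugate addition by the ring carbon ortho to OH and para to OEt (the other ortho position lies between two oxygens and is hindered), and the Z-cinnamate 18 lactonises in place. Phenol 16 is a 3,4-dioxygenated phenol, the substrate class for which this annulation is used; ring B is deactivated by its lactone and does not compete.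

Step 9
Reactants: 19 6-[(6,7-dimethoxy-2-oxo-2H-chromen-5-yl)oxy]-7-ethoxy-2H-chromen-2-one
Product: 20 6-[(6,7-dihydroxy-2-oxo-2H-chromen-5-yl)oxy]-7-hydroxy-2H-chromen-2-one (target)
Conditions: BBr3 (excess), CH2Cl2, −78 → 25 °C; then H2O
Reagents that add atoms: none
Why: Lewis-acid dealkylation of aryl alkyl ethers: bromide attacks the O-alkyl carbon of each boron-complexed ether, removing the two methyl groups and the ethyl group, while the diaryl ether and both lactones are inert. The acidic, non-oxidising conditions protect the catechol.

## Compound list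

1 | 6-hydroxy-7-methoxy-2H-chromen-2-one (isoscopoletin) | COc1cc2oc(=O)ccc2cc1O | starting material
2 | 6-hydroxy-5-(hydroxymethyl)-7-methoxy-2H-chromen-2-one (bound to magnesium in the flask) | COc1cc2oc(=O)ccc2c(CO)c1O | intermediate
3 | 6-hydroxy-7-methoxy-2-oxo-2H-chromene-5-carbaldehyde | COc1cc2oc(=O)ccc2c(C=O)c1O | intermediate
4 | 6,7-dimethoxy-2-oxo-2H-chromene-5-carbaldehyde | COc1cc2oc(=O)ccc2c(C=O)c1OC | intermediate
5 | 6,7-dimethoxy-2-oxo-2H-chromen-5-yl formate | COc1cc2oc(=O)ccc2c(OC=O)c1OC | intermediate
6 | 5-hydroxy-6,7-dimethoxy-2H-chromen-2-one | COc1cc2oc(=O)ccc2c(O)c1OC | intermediate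
7 | methyl 2-hydroxybut-3-enoate (racemic) | C=CC(O)C(=O)OC | starting material
8 | methyl 2-[(6,7-dimethoxy-2-oxo-2H-chromen-5-yl)oxy]but-3-enoate (racemic) | C=CC(Oc1c(OC)c(OC)cc2oc(=O)ccc12)C(=O)OC | intermediate
9 | 2-[(6,7-dimethoxy-2-oxo-2H-chromen-5-yl)oxy]but-3-enoic acid (racemic) | C=CC(Oc1c(OC)c(OC)cc2oc(=O)ccc12)C(=O)O | intermediate
10 | 2-[(6,7-dimethoxy-2-oxo-2H-chromen-5-yl)oxy]but-3-enoyl chloride (racemic) | C=CC(Oc1c(OC)c(OC)cc2oc(=O)ccc12)C(Cl)=O | intermediate
11 | ethoxyacetylene (ethoxyethyne) | C#COCC | starting material
12 | 5-[(1-oxobuta-1,3-dien-2-yl)oxy]-6,7-dimethoxy-2H-chromen-2-one (aryloxy(vinyl)ketene) | C=CC(=C=O)Oc1c(OC)c(OC)cc2oc(=O)ccc12 | intermediate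
13 | 5-[(1-ethenyl-2-ethoxy-4-oxocyclobut-2-en-1-yl)oxy]-6,7-dimethoxy-2H-chromen-2-one (racemic) | C=CC1(Oc2c(OC)c(OC)cc3oc(=O)ccc23)C(OCC)=CC1=O | intermediate
14 | 5-{[(3Z)-4-ethoxy-6-oxohexa-1,3,5-trien-3-yl]oxy}-6,7-dimethoxy-2H-chromen-2-one (dienylketene) | C=C/C(Oc1c(OC)c(OC)cc2oc(=O)ccc12)=C(\C=C=O)OCC | intermediate
15 | 5-[(6-ethoxy-4-oxocyclohexa-1,5-dien-1-yl)oxy]-6,7-dimethoxy-2H-chromen-2-one | CCOC1=CC(=O)CC=C1Oc1c(OC)c(OC)cc2oc(=O)ccc12 | intermediate
16 | 5-(2-ethoxy-4-hydroxyphenoxy)-6,7-dimethoxy-2H-chromen-2-one | CCOc1cc(O)ccc1Oc1c(OC)c(OC)cc2oc(=O)ccc12 | intermediate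
17 | ethyl propiolate (ethyl prop-2-ynoate) | C#CC(=O)OCC | starting material
18 | ethyl (2Z)-3-{5-[(6,7-dimethoxy-2-oxo-2H-chromen-5-yl)oxy]-4-ethoxy-2-hydroxyphenyl}prop-2-enoate | CCOC(=O)/C=C\c1cc(Oc2c(OC)c(OC)cc3oc(=O)ccc23)c(OCC)cc1O | intermediate
19 | 6-[(6,7-dimethoxy-2-oxo-2H-chromen-5-yl)oxy]-7-ethoxy-2H-chromen-2-one | CCOc1cc2oc(=O)ccc2cc1Oc1c(OC)c(OC)cc2oc(=O)ccc12 | intermediate
20 | 6-[(6,7-dihydroxy-2-oxo-2H-chromen-5-yl)oxy]-7-hydroxy-2H-chromen-2-one | O=c1ccc2cc(Oc3c(O)c(O)cc4oc(=O)ccc34)c(O)cc2o1 | target

## Step count and least certain steps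

Total: 9 steps. Longest linear sequence: 9 steps, from 1 to 20; compounds 7, 11 and 17 enter as purchased reagents.

**Step 7 (key step).** The most likely failure is self-condensation of the ketene, by dimerisation or amine-initiated oligomerisation, running faster than its capture by 11. Alkoxy-substituted ketenes are short-lived, and the base that forms them also adds to them. A second risk is hydrolytic loss of the vinylogous ester in 13 before the thermal stage.

The fallback uses only known chemistry and gives up building ring A. It sets out from 6 and returns at 16.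
- Phenol 6 is arylated by formyl-activated nucleophilic aromatic substitution with 3-ethoxy-4-fluorobenzaldehyde (K2CO3, DMF, 100 °C), giving 4-[(6,7-dimethoxy-2-oxo-2H-chromen-5-yl)oxy]-3-ethoxybenzaldehyde F1.
- Baeyer–Villiger oxidation with mCPBA gives 4-[(6,7-dimethoxy-2-oxo-2H-chromen-5-yl)oxy]-3-ethoxyphenyl formate F2.
- Methanolysis of F2 gives 16.

**Step 4.** The phenoxide may attack the alkene terminus (SN2′) instead of the carbinol carbon, or the reduced azo reagent may be alkylated in place of the hindered phenoxide.

The fallback sets out from 6 and returns at 8.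
- Phenol 6 is alkylated at the activated position of methyl 2,4-dibromobutanoate (K2CO3, acetone), giving methyl 4-bromo-2-[(6,7-dimethoxy-2-oxo-2H-chromen-5-yl)oxy]butanoate F3.
- Phenylselenide (from PhSeSePh and NaBH4, EtOH, 0 °C) displaces the primary bromide, giving methyl 2-[(6,7-dimethoxy-2-oxo-2H-chromen-5-yl)oxy]-4-(phenylselanyl)butanoate F4.
- Oxidation with H2O2 gives methyl 2-[(6,7-dimethoxy-2-oxo-2H-chromen-5-yl)oxy]-4-(phenylseleninyl)butanoate F5, which is not isolated; syn-elimination can only form the terminal alkene of 8.

**Step 5.** The double bond may migrate into conjugation with the carboxyl group through deprotonation at C2, and hydroxide may open the lactone.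

The fallback turns the migration to use. It sets out from 8 and returns at ketene 12 inside step 7.
- DBU in CH2Cl2 isomerises 8 to methyl 2-[(6,7-dimethoxy-2-oxo-2H-chromen-5-yl)oxy]but-2-enoate F6 (E/Z mixture; either isomer serves).
- LiOH, then acid, gives 2-[(6,7-dimethoxy-2-oxo-2H-chromen-5-yl)oxy]but-2-enoic acid F7.
- Oxalyl chloride with catalytic DMF gives 2-[(6,7-dimethoxy-2-oxo-2H-chromen-5-yl)oxy]but-2-enoyl chloride F8.
- Et3N removes a gamma-hydrogen of F8 (1,4-dehydrochlorination, the usual way to vinylketenes from alpha,beta-unsaturated acid chlorides), giving the same ketene 12.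

**Step 8.** Transesterification at the phenol oxygen may occur without C–C bond formation, conjugate addition may take place at the crowded ortho position between OH and OEt, or the ethyl ether may be lost under the Lewis acid at 100 °C.

The fallback sets out from 16 and returns at 19.
- Magnesium-mediated ortho-formylation (MgCl2, Et3N, paraformaldehyde, MeCN, reflux) at the less hindered ortho position gives 5-[(6,7-dimethoxy-2-oxo-2H-chromen-5-yl)oxy]-4-ethoxy-2-hydroxybenzaldehyde F9.
- Wittig reaction with ethyl (triphenylphosphoranylidene)acetate in N,N-diethylaniline at reflux gives ethyl (2E)-3-{5-[(6,7-dimethoxy-2-oxo-2H-chromen-5-yl)oxy]-4-ethoxy-2-hydroxyphenyl}prop-2-enoate F10, which is not isolated; at that temperature it isomerises and lactonises to 19.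

## Further compounds

F1 | step 7 | 4-[(6,7-dimethoxy-2-oxo-2H-chromen-5-yl)oxy]-3-ethoxybenzaldehyde | CCOc1cc(C=O)ccc1Oc1c(OC)c(OC)cc2oc(=O)ccc12
F2 | step 7 | 4-[(6,7-dimethoxy-2-oxo-2H-chromen-5-yl)oxy]-3-ethoxyphenyl formate | CCOc1cc(OC=O)ccc1Oc1c(OC)c(OC)cc2oc(=O)ccc12
F3 | step 4 | methyl 4-bromo-2-[(6,7-dimethoxy-2-oxo-2H-chromen-5-yl)oxy]butanoate (racemic) | COC(=O)C(CCBr)Oc1c(OC)c(OC)cc2oc(=O)ccc12
F4 | step 4 | methyl 2-[(6,7-dimethoxy-2-oxo-2H-chromen-5-yl)oxy]-4-(phenylselanyl)butanoate (racemic) | COC(=O)C(CC[Se]c1ccccc1)Oc1c(OC)c(OC)cc2oc(=O)ccc12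
F5 | step 4 | methyl 2-[(6,7-dimethoxy-2-oxo-2H-chromen-5-yl)oxy]-4-(phenylseleninyl)butanoate (mixture of stereoisomers) | COC(=O)C(CC[Se](=O)c1ccccc1)Oc1c(OC)c(OC)cc2oc(=O)ccc12
F6 | step 5 | methyl 2-[(6,7-dimethoxy-2-oxo-2H-chromen-5-yl)oxy]but-2-enoate (E/Z mixture) | CC=C(Oc1c(OC)c(OC)cc2oc(=O)ccc12)C(=O)OC
F7 | step 5 | 2-[(6,7-dimethoxy-2-oxo-2H-chromen-5-yl)oxy]but-2-enoic acid (E/Z mixture) | CC=C(Oc1c(OC)c(OC)cc2oc(=O)ccc12)C(=O)O
F8 | step 5 | 2-[(6,7-dimethoxy-2-oxo-2H-chromen-5-yl)oxy]but-2-enoyl chloride (E/Z mixture) | CC=C(Oc1c(OC)c(OC)cc2oc(=O)ccc12)C(Cl)=O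
F9 | step 8 | 5-[(6,7-dimethoxy-2-oxo-2H-chromen-5-yl)oxy]-4-ethoxy-2-hydroxybenzaldehyde | CCOc1cc(O)c(C=O)cc1Oc1c(OC)c(OC)cc2oc(=O)ccc12
F10 | step 8 | ethyl (2E)-3-{5-[(6,7-dimethoxy-2-oxo-2H-chromen-5-yl)oxy]-4-ethoxy-2-hydroxyphenyl}prop-2-enoate | CCOC(=O)/C=C/c1cc(Oc2c(OC)c(OC)cc3oc(=O)ccc23)c(OCC)cc1O
A1 | alternative 1 | 6-[(6,7-dimethoxy-2-oxo-2H-chromen-5-yl)oxy]-7-methoxy-2H-chromen-2-one | O=c1ccc2cc(Oc3c(OC)c(OC)cc4oc(=O)ccc34)c(OC)cc2o1
A2 | alternative 1 | (2E)-3-{2-[5-[(E)-2-carboxyethenyl]-2-methoxyphenoxy]-3,4-dimethoxyphenyl}prop-2-enoic acid | OC(=O)/C=C/c1ccc(OC)c(Oc2c(OC)c(OC)ccc2/C=C/C(O)=O)c1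
A3 | alternative 2 | 2-(2,4-dimethoxyphenoxy)-4,6-dihydroxy-3-methoxybenzaldehyde | O=Cc1c(O)cc(O)c(OC)c1Oc1ccc(OC)cc1OC
A4 | alternative 2 | 1,4-dimethoxy-1,3-bis(trimethylsilyloxy)buta-1,3-diene | COC=C(O[Si](C)(C)C)C=C(OC)O[Si](C)(C)C
A5 | alternative 2 | 3-(2,4-dimethoxyphenoxy)prop-2-ynal | O=CC#COc1ccc(OC)cc1OC
A6 | alternative 3 | 6-hydroxy-5-(2-hydroxy-4-methoxyphenoxy)-7-methoxy-2H-chromen-2-one | COc1ccc(Oc2c(O)c(OC)cc3oc(=O)ccc23)c(O)c1
A7 | alternative 3 | 5-(2-formyl-4-methoxyphenoxy)-7-methoxy-2-oxo-2H-chromene-6-carbaldehyde | COc1ccc(Oc2c(C=O)c(OC)cc3oc(=O)ccc23)c(C=O)c1
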